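## Retrosynthetic overview

- Numbering: ring A is the arene C4a–C5–C6–C7–C8–C8a. Ring B is the lactone C1(=O)–O2–C3–C4–C4a–C8a. The side chain is C1'–C11' with the ketone at C6'.
- 17 ⇐ 15 by cleaving the C8–OMe group under chelation by C1=O. 15 ⇐ isocoumarin 13 by enantioselective hydrogenation of C3=C4, which sets C3 while the ketone is masked as a dioxolane.
- 13 ⇐ aryne 11 + terminal alkyne 10 + CO2 in one copper-catalysed operation. It forms C4a–C4, then C8a–C1, then O2–C3, and this last bond closes ring B (6-endo-dig).
- Enabling feature: both arms of ring B (C4 and C1) stand on the neighbouring ring A carbons C4a and C8a, and C8 next to C8a carries oxygen. Ring A is therefore a 3-alkoxyaryne C4a≡C8a, polarised by that oxygen so that the carbon nucleophile goes to C4a and the metal, then CO2, to C8a.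
- Ring order: ring A is bought (1), the temporary dioxolane is made in step 4, ring B in step 5, and the dioxolane is removed in step 6. The fragments are 5 (two steps from 1) and 10 (two steps from 6 and 7).

Key step: step 5

Assumption: the (S,S)-NHC/(S,S)-diamine ruthenium catalyst of step 6 is taken to deliver the (R)-lactone; should a test run show the opposite sense, the mirror-image catalyst is used and nothing else changes.

## Route

Step 1
Reactants: 1 3,5-dimethoxyphenol
Product: 2 2-bromo-3,5-dimethoxyphenol
Conditions: NBS (1.0 equiv), i-Pr2NH (10 mol %), CH2Cl2, −78 °C → 0 °C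
Reagents that add atoms: N-bromosuccinimide, O=C1CCC(=O)N1Br
Why: Electrophilic aromatic bromination under amine catalysis, which delivers bromine ortho to the free hydroxyl group, should favour C2 (ortho to OH, para to the C5 methoxy group, two equivalent sites) over C4, which is squeezed between two methoxy groups, and one equivalent of NBS at low temperature limits double bromination.

Step 2
Reactants: 2 2-bromo-3,5-dimethoxyphenol
Product: 5 3,5-dimethoxy-2-(trimethylsilyl)phenyl trifluoromethanesulfonate, via aryl silyl ether 3 (not isolated), via lithium silylphenoxide 4 (not isolated)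
Conditions: (Me3Si)2NH, THF, reflux, then evaporation; n-BuLi, THF, −78 °C; Tf2O, −78 °C → rt
Reagents that add atoms: hexamethyldisilazane, C[Si](C)(C)N[Si](C)(C)C; trifluoromethanesulfonic anhydride, O=S(=O)(OS(=O)(=O)C(F)(F)F)C(F)(F)F
Why: O-silylation, bromine–lithium exchange, retro-Brook rearrangement (anionic 1,3-shift of silicon from oxygen to the lithiated C2) and O-triflation of the phenoxide set free make up the standard sequence to 2-silylaryl triflates, and the two methoxy groups are inert to it.

Step 3
Reactants: 6 oct-7-ynoic acid; 7 pentylmagnesium bromide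
Product: 9 tridec-12-yn-6-one, via oct-7-ynoyl chloride 8 (not isolated)
Conditions: (COCl)2, DMF (cat.), CH2Cl2, 0 °C → rt, then evaporation; 7 (1.05 equiv), Fe(acac)3 (3 mol %), THF, −78 °C
Reagents that add atoms: none
Why: Acid chloride formation followed by iron-catalysed acylation of a Grignard reagent, which at −78 °C is much faster than deprotonation of the terminal alkyne or addition to the ketone formed, should stop cleanly at 9.

Step 4
Reactants: 9 tridec-12-yn-6-one
Product: 10 2-(hept-6-yn-1-yl)-2-pentyl-1,3-dioxolane
Conditions: HOCH2CH2OH (3 equiv), p-TsOH·H2O (5 mol %), toluene, reflux, azeotropic removal of water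
Reagents that add atoms: ethylene glycol, OCCO
Why: Acid-catalysed ketalisation driven by water removal masks the C6' ketone, which would otherwise be enolised under the basic fluoride conditions of step 5 and reduced by the catalyst of step 6, while the terminal alkyne is inert.

Step 5
Reactants: 5 3,5-dimethoxy-2-(trimethylsilyl)phenyl trifluoromethanesulfonate; 10 2-(hept-6-yn-1-yl)-2-pentyl-1,3-dioxolane
Product: 13 6,8-dimethoxy-3-[5-(2-pentyl-1,3-dioxolan-2-yl)pentyl]-1H-isochromen-1-one, via 3,5-dimethoxybenzyne 11 (not isolated), via copper alkynylbenzoate 12 (not isolated)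
Conditions: [CuCl(IPr)] (10 mol %; IPr = 1,3-bis(2,6-diisopropylphenyl)imidazol-2-ylidene), CsF (3 equiv), Cs2CO3 (20 mol %), CO2 (1 atm), MeCN–THF 1:1, 80 °C, slow addition of 5
Reagents that add atoms: carbon dioxide, O=C=O
Why: Fluoride removes the silyl group of 5 and triflate leaves, giving aryne 11; the copper acetylide formed from 10, [CuCl(IPr)] and carbonate adds across the strained C4a≡C8a bond, the new aryl–copper bond at C8a inserts CO2 to give carboxylate 12, and its oxygen attacks the copper-activated alkyne carbon C3, after which the C4–Cu bond is protonated by a further molecule of 10, which releases 13 and renews the acetylide. The closest known reaction type is exactly this NHC–copper-catalysed three-component coupling of arynes from 2-silylaryl triflates, terminal alkynes and CO2 to 3-substituted isocoumarins, used here on a new pair of partners. Ring B is the only ring closed, in the 6-endo-dig mode, by formation of the O2–C3 bond. No stereocentre arises, since C3 stays sp2 until step 6. The step needs regioselective addition to the unsymmetrical aryne, and the methoxy group on C8 beside the triple bond secures it: its inductive pull distorts the aryne so that the remote carbon C4a is the more linear and electrophilic end and the charge (copper) builds up at C8a next to oxygen, while the C6 methoxy group is too far away to matter, so the alkynyl group ends on C4a and CO2 on C8a. It also needs CO2 capture to outrun protonation of the aryl–copper species and 6-endo to beat 5-exo closure, which slow aryne release into a CO2-saturated solution, the nucleophilic NHC-bound aryl–copper bond, the alkyl substituent on C3 and the thermodynamic pull of the conjugated 2-pyranone at 80 °C are expected to provide.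

Step 6
Reactants: 13 6,8-dimethoxy-3-[5-(2-pentyl-1,3-dioxolan-2-yl)pentyl]-1H-isochromen-1-one
Product: 15 (3R)-6,8-dimethoxy-3-(6-oxoundecyl)-3,4-dihydro-1H-isochromen-1-one, via ketal lactone 14 (not isolated)
Conditions: catalyst prepared from [Ru(cod)(2-methylallyl)2], (S,S)-SINpEt·HBF4 (1,3-bis[(S)-1-(naphthalen-1-yl)ethyl]imidazolinium tetrafluoroborate), KOt-Bu and (S,S)-1,2-diphenylethane-1,2-diamine (3 mol % Ru), NaOt-Bu (10 mol %), H2 (50 bar), toluene, 25 °C; then 1 M aq. HCl, THF, rt
Reagents that add atoms: water, O
Why: Catalytic asymmetric hydrogenation of an isocoumarin with a chiral ruthenium NHC–diamine catalyst, a reaction type established for 3-alkyl- and 8-methoxy-substituted isocoumarins, adds H2 to one face of the flat C3=C4 bond under catalyst control and so sets C3 as R, the dioxolane shields the side-chain ketone that this catalyst would otherwise reduce, and the acidic work-up hydrolyses only the ketal because C3 is not enolisable and the lactone is stable to dilute acid.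

Step 7
Reactants: 15 (3R)-6,8-dimethoxy-3-(6-oxoundecyl)-3,4-dihydro-1H-isochromen-1-one
Product: 17 (3R)-8-hydroxy-6-methoxy-3-(6-oxoundecyl)-3,4-dihydro-1H-isochromen-1-one, via boron chelate 16 (not isolated)
Conditions: BCl3 (2.5 equiv), CH2Cl2, −78 → −10 °C; then H2O
Reagents that add atoms: none
Why: Chelation-controlled Lewis acid cleavage of an aryl methyl ether holds BCl3 between the lactone carbonyl oxygen on C1 and the peri methoxy oxygen on C8 in a six-membered chelate, so that chloride removes only that methyl group, the unchelated C6 methoxy group, the ketone and the C3 stereocentre stay untouched at low temperature, and water hydrolyses chelate 16 to the hydrogen-bonded phenol 17.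

## Compound list

1 | 3,5-dimethoxyphenol | COc1cc(O)cc(OC)c1 | starting material
2 | 2-bromo-3,5-dimethoxyphenol | COc1cc(O)c(Br)c(OC)c1 | intermediate
3 | (2-bromo-3,5-dimethoxyphenoxy)trimethylsilane | COc1cc(O[Si](C)(C)C)c(Br)c(OC)c1 | intermediate
4 | lithium 3,5-dimethoxy-2-(trimethylsilyl)phenoxide | COc1cc([O-])c([Si](C)(C)C)c(OC)c1.[Li+] | intermediate
5 | 3,5-dimethoxy-2-(trimethylsilyl)phenyl trifluoromethanesulfonate | COc1cc(OS(=O)(=O)C(F)(F)F)c([Si](C)(C)C)c(OC)c1 | intermediate
6 | oct-7-ynoic acid | C#CCCCCCC(=O)O | starting material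
7 | pentylmagnesium bromide | CCCCC[Mg]Br | starting material
8 | oct-7-ynoyl chloride | C#CCCCCCC(=O)Cl | intermediate
9 | tridec-12-yn-6-one | CCCCCC(=O)CCCCCC#C | intermediate
10 | 2-(hept-6-yn-1-yl)-2-pentyl-1,3-dioxolane | CCCCCC1(CCCCCC#C)OCCO1 | intermediate
11 | 3,5-dimethoxybenzyne (1,2-didehydro-3,5-dimethoxybenzene) | COC1=CC(OC)=CC#C1 | intermediate
12 | copper 2,4-dimethoxy-6-[7-(2-pentyl-1,3-dioxolan-2-yl)hept-1-yn-1-yl]benzoate (NHC ligand on copper omitted) | CCCCCC1(CCCCCC#Cc2cc(OC)cc(OC)c2C(=O)O[Cu])OCCO1 | intermediate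
13 | 6,8-dimethoxy-3-[5-(2-pentyl-1,3-dioxolan-2-yl)pentyl]-1H-isochromen-1-one | CCCCCC1(CCCCCC2=Cc3cc(OC)cc(OC)c3C(=O)O2)OCCO1 | intermediate
14 | (3R)-6,8-dimethoxy-3-[5-(2-pentyl-1,3-dioxolan-2-yl)pentyl]-3,4-dihydro-1H-isochromen-1-one | CCCCCC1(CCCCC[C@@H]2Cc3cc(OC)cc(OC)c3C(=O)O2)OCCO1 | intermediate
15 | (3R)-6,8-dimethoxy-3-(6-oxoundecyl)-3,4-dihydro-1H-isochromen-1-one | CCCCCC(=O)CCCCC[C@@H]1Cc2cc(OC)cc(OC)c2C(=O)O1 | intermediate
16 | (3R)-8-(dichloroboryloxy)-6-methoxy-3-(6-oxoundecyl)-3,4-dihydro-1H-isochromen-1-one | CCCCCC(=O)CCCCC[C@@H]1Cc2cc(OC)cc(OB(Cl)Cl)c2C(=O)O1 | intermediate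
17 | (3R)-8-hydroxy-6-methoxy-3-(6-oxoundecyl)-3,4-dihydro-1H-isochromen-1-one | CCCCCC(=O)CCCCC[C@@H]1Cc2cc(OC)cc(O)c2C(=O)O1 | target

## Step count and risks

Total step count: 7. Longest linear sequence: 5 steps (1, 2, 5, 6, 7 or 3, 4, 5, 6, 7).

**Step 5.**
- The three-component channel may be eroded in four ways: protonation of the aryl–copper intermediate before CO2 is taken up, carboxylation of the copper acetylide in place of its addition to the aryne, self-reaction of the aryne, or 5-exo closure.
- The fallback sets out from 2 and 10 and comes back at 13. It makes the three bonds one after the other by cross-coupling chemistry without an aryne.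
- Phenol 2 is triflated (Tf2O, pyridine, CH2Cl2, 0 °C) to 2-bromo-3,5-dimethoxyphenyl trifluoromethanesulfonate F1.
- A Sonogashira coupling with 10 (PdCl2(PPh3)2, CuI, Et3N, DMF, 60 °C) follows. It should take place at the C–OTf carbon, which is meta to both methoxy groups and has one ortho neighbour. The C–Br carbon is ortho and para to the donors and flanked on both sides. The product is 2-[7-(2-bromo-3,5-dimethoxyphenyl)hept-6-yn-1-yl]-2-pentyl-1,3-dioxolane F2.
- Bromine–lithium exchange (n-BuLi, THF, −78 °C), CO2 and work-up at pH 4–5 give 2,4-dimethoxy-6-[7-(2-pentyl-1,3-dioxolan-2-yl)hept-1-yn-1-yl]benzoic acid F3.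
- Copper-catalysed 6-endo-dig cycloisomerisation ([CuCl(IPr)], Cs2CO3 cat., MeCN, 80 °C) then forms the same O2–C3 bond and gives 13.

**Step 6.**
- Facial selectivity may be poor, reduction of the pseudo-aromatic pyranone carrying a long chain and two methoxy groups may be sluggish, or the alkoxide base may open the lactone.
- The fallback sets out from 13 and comes back at 15. It replaces alkene hydrogenation by enzymatic ketone reduction.
- Saponification (KOH, EtOH–H2O, rt) opens 13 at C1. This keeps the O–C3 bond as a ketone and gives 2,4-dimethoxy-6-[2-oxo-7-(2-pentyl-1,3-dioxolan-2-yl)heptyl]benzoic acid F4, handled as its potassium salt.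
- An NADPH-dependent alcohol dehydrogenase chosen from a panel for bulky ketones (i-PrOH as hydride source, phosphate buffer pH 7.5, 30 °C) reduces the only free ketone. The product is 2-[(2R)-2-hydroxy-7-(2-pentyl-1,3-dioxolan-2-yl)heptyl]-4,6-dimethoxybenzoic acid F5.
- 1 M aq. HCl in THF at rt then lactonises F5 and hydrolyses the ketal in one operation to 15.

**Step 1.**
- Bromination may also run at C4, or twice, on this very electron-rich phenol, and the isomers may be hard to separate.
- The fallback sets out from 1 and comes back at 5, bypassing steps 1 and 2. It places silicon by directed ortho-metalation in place of halogenation.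
- Carbamoylation (ClC(=O)NEt2, K2CO3, MeCN, reflux) gives 3,5-dimethoxyphenyl N,N-diethylcarbamate F6.
- Lithiation between the carbamate and the methoxy group (s-BuLi, TMEDA, THF, −78 °C), then Me3SiCl, gives 3,5-dimethoxy-2-(trimethylsilyl)phenyl N,N-diethylcarbamate F7.
- LiAlH4 (THF, 0 °C → rt) removes the carbamoyl group to give 3,5-dimethoxy-2-(trimethylsilyl)phenol F8.
- Tf2O with pyridine (CH2Cl2, 0 °C) gives 5.

Further compounds
F1 | step 5 | 2-bromo-3,5-dimethoxyphenyl trifluoromethanesulfonate | COc1cc(OS(=O)(=O)C(F)(F)F)c(Br)c(OC)c1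
F2 | step 5 | 2-[7-(2-bromo-3,5-dimethoxyphenyl)hept-6-yn-1-yl]-2-pentyl-1,3-dioxolane | CCCCCC1(CCCCCC#Cc2cc(OC)cc(OC)c2Br)OCCO1
F3 | step 5 | 2,4-dimethoxy-6-[7-(2-pentyl-1,3-dioxolan-2-yl)hept-1-yn-1-yl]benzoic acid | CCCCCC1(CCCCCC#Cc2cc(OC)cc(OC)c2C(=O)O)OCCO1
F4 | step 6 | 2,4-dimethoxy-6-[2-oxo-7-(2-pentyl-1,3-dioxolan-2-yl)heptyl]benzoic acid | CCCCCC1(CCCCCC(=O)Cc2cc(OC)cc(OC)c2C(=O)O)OCCO1
F5 | step 6 | 2-[(2R)-2-hydroxy-7-(2-pentyl-1,3-dioxolan-2-yl)heptyl]-4,6-dimethoxybenzoic acid | CCCCCC1(CCCCC[C@@H](O)Cc2cc(OC)cc(OC)c2C(=O)O)OCCO1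
F6 | step 1 | 3,5-dimethoxyphenyl N,N-diethylcarbamate | CCN(CC)C(=O)Oc1cc(OC)cc(OC)c1
F7 | step 1 | 3,5-dimethoxy-2-(trimethylsilyl)phenyl N,N-diethylcarbamate | CCN(CC)C(=O)Oc1cc(OC)cc(OC)c1[Si](C)(C)C
F8 | step 1 | 3,5-dimethoxy-2-(trimethylsilyl)phenol | COc1cc(O)c([Si](C)(C)C)c(OC)c1
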